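**Retrosynthetic overview**
1. Target 14 ⇒ hydrocarbon 11: both C3–O bonds are made last, by a twofold enzymatic C3–H hydroxylation that sets C3 and C3'.
2. 11 ⇒ acids 6 (Δ7 half) + 8 (8β-H half): the C11–C11' bond comes from a doubly decarboxylative alkyl–alkyl cross-coupling.
3. 6 and 8 ⇒ one exo-methylene ester 4, by MHAT isomerisation (gives Δ7) or MHAT hydrogenation (sets C8').
4. 4 ⇒ (+)-sclareolide 1 by lactone opening and dehydration.
5. No ring is formed: rings A and B of both halves, with C5, C9 and C10, are taken intact from 1.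

Assumption: the target SMILES is read as the onocerane-type C30 diol of the (+)-sclareolide absolute series. One half has 3β-OH, 5α-H, 9α-H, 10β-CH3 and Δ7; the other has 3'β-OH, 5'α-H, 8'β-H (8'α-CH3, equatorial), 9'α-H and 10'β-CH3.

Numbering in names: C1–C10 is the decalin, C11 the CH2 on C9, C12 the carboxyl carbon of the C16 compounds, C17 the carbon on C8. Primes mark the saturated half; the halves are joined C11–C11'. α/β follow the usual terpenoid drawing (C10 methyl = β).

**Step 1**
Reactants: 1 (+)-sclareolide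
Product: 3 methyl 8α-hydroxy-13,14,15,16-tetranorlabdan-12-oate, via potassium 8α-hydroxy carboxylate 2 (not isolated)
Conditions: KOH, MeOH, reflux; evaporate; MeI, DMF, rt
Reagents that add atoms: potassium hydroxide, [K+].[OH-]; iodomethane, CI
Why: Lactone saponification (acyl–oxygen cleavage) followed by SN2 O-methylation of the carboxylate traps the open form before it can relactonise; no stereocentre is touched, so the 8α-OH of sclareolide is kept.

**Step 2**
Reactants: 3 methyl 8α-hydroxy-13,14,15,16-tetranorlabdan-12-oate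
Product: 4 methyl 13,14,15,16-tetranorlabd-8(17)-en-12-oate
Conditions: SOCl2, pyridine, CH2Cl2, −78 °C; AgNO3-silica chromatography
Reagents that add atoms: none
Why: Tertiary-alcohol dehydration through the chlorosulfite by E2 elimination: the equatorial 8α leaving group has no anti-periplanar ring hydrogen, so a C17 hydrogen is lost and the exocyclic alkene results; any Δ7 isomer carried along converges in steps 3 and 4, and C5, C9, C10 are untouched.

**Step 3**
Reactants: 4 methyl 13,14,15,16-tetranorlabd-8(17)-en-12-oate (about three quarters of the material)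
Product: 6 13,14,15,16-tetranorlabd-7-en-12-oic acid, via Δ7 methyl ester 5 (not isolated)
Conditions: Co(salen)Cl (salen = N,N'-bis(3,5-di-tert-butylsalicylidene)-1,2-cyclohexanediaminate; trivalent cobalt; 3 mol %), PhSiH3 (6 mol %), benzene, rt; then LiOH, THF/MeOH/H2O, 50 °C; cold 1 M HCl to pH 3
Reagents that add atoms: lithium hydroxide, [Li+].[OH-]
Why: MHAT (metal-hydride hydrogen-atom-transfer) alkene isomerisation: the cobalt hydride adds H to C17 to give the tertiary C8 radical, and cobalt then removes the accessible C7–H instead of the C9–H flanked by quaternary C10, giving the trisubstituted Δ7 alkene with C9 intact; ester saponification follows, with a brief cold acidification to avoid relactonisation.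

**Step 4**
Reactants: 4 methyl 13,14,15,16-tetranorlabd-8(17)-en-12-oate (about one quarter of the material)
Product: 8 (8β-H)-13,14,15,16-tetranorlabdan-12-oic acid (8α-CH3), via saturated methyl ester 7 (not isolated)
Conditions: Mn(dpm)3 (tris(2,2,6,6-tetramethyl-3,5-heptanedionato)manganese, trivalent manganese; 10 mol %), PhSiH3, t-BuOOH, i-PrOH, rt; then LiOH, THF/H2O, 50 °C; HCl work-up
Reagents that add atoms: lithium hydroxide, [Li+].[OH-]
Why: MHAT radical hydrogenation: H adds to C17, and the tertiary C8 radical, pyramidalised with its methyl equatorial, is expected to take the second hydrogen axially on the β face, giving the thermodynamically preferred 8β-H/8α-CH3 epimer (diequatorial with C11, no syn-axial CH3/CH3 contact with the C10 methyl), the opposite of α-face delivery by heterogeneous hydrogenation; saponification follows.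

**Step 5**
Reactants: 6 13,14,15,16-tetranorlabd-7-en-12-oic acid (3 equiv); 8 (8β-H)-13,14,15,16-tetranorlabdan-12-oic acid (1 equiv)
Product: 11 (8'β-H)-11-(drim-7-en-11-yl)drimane, the 3,3'-dideoxy target, via Δ7 N-acyloxyphthalimide 9 (not isolated), via saturated N-acyloxyphthalimide 10 (not isolated)
Conditions: N-hydroxyphthalimide, DIC, DMAP (cat.), CH2Cl2, rt; solvent swap to NMP; NiCl2·6H2O (20 mol %), 2,2′:6′,2″-terpyridine (20 mol %), AgNO3 (30 mol %), Mg anode/reticulated vitreous carbon cathode, constant current, rt; AgNO3-silica chromatography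
Reagents that add atoms: none
Why: Carbodiimide esterification to the redox-active esters, then nickel-electrocatalytic doubly decarboxylative alkyl–alkyl cross-coupling: single-electron reduction of each ester expels CO2 and phthalimide to give the primary C11 and C11' radicals, which nickel joins; the excess of 6 biases the statistical mixture towards the cross product based on 8, the two homodimers differ from 11 by one C=C each and separate on AgNO3-silica, and no stereocentre is involved because both radicals sit on CH2.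

**Step 6**
Reactants: 11 (8'β-H)-11-(drim-7-en-11-yl)drimane
Product: 14 target diol (CNP0194061.1), via ene-half 3β-mono-ol 12 (not isolated), via saturated-half 3'β-mono-ol 13 (not isolated)
Conditions: engineered P450 BM3 (CYP102A1) variant (heme-iron monooxygenase, clarified E. coli lysate), NADP+ (cat.), phosphite dehydrogenase, Na2HPO3, air, KPi buffer pH 8.0, 2-hydroxypropyl-β-cyclodextrin, 5 % DMSO, 25 °C
Reagents that add atoms: dioxygen, O=O
Why: Proposed new method: twofold, terminus-selective C–H hydroxylation (C–O bond formation) of an unfunctionalised C30 bis-drimane by a P450 BM3 variant re-screened on 11, 12 and 13 (site saturation of channel-mouth residues of a sclareolide 3β-hydroxylase), a substrate class on which this reactivity has not been shown; each 4,4,10-trimethyl-trans-decalin end of 11 is locally identical to ring A of sclareolide, so the end bound above the heme presents its equatorial 3β-H to the iron-oxo porphyrin radical cation, hydrogen abstraction and oxygen rebound occur on the same face with retention to give the 3β (3S) alcohol, the released mono-ol rebinds through its other end for the second hydroxylation, and the Δ7 alkene lies two rings away from the oxidant while the rest of the molecule fills the long fatty-acid channel; the closest known reaction type is the BM3-variant-catalysed 3β-hydroxylation of sclareolide and sclareol.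

**Compound list**
1 | (+)-sclareolide (8α,12-lactone; 5α-H, 9α-H, 10β-CH3, 8β-CH3) | O=C1C[C@H]2[C@](C)(O1)CC[C@H]3C(C)(C)CCC[C@]23C | starting material
2 | potassium 8α-hydroxy-13,14,15,16-tetranorlabdan-12-oate | [K+].[O-]C(=O)C[C@H]1[C@](C)(O)CC[C@H]2C(C)(C)CCC[C@]12C | intermediate
3 | methyl 8α-hydroxy-13,14,15,16-tetranorlabdan-12-oate (5α-H, 9α-H, 10β-CH3, 8β-CH3) | COC(=O)C[C@H]1[C@](C)(O)CC[C@H]2C(C)(C)CCC[C@]12C | intermediate
4 | methyl 13,14,15,16-tetranorlabd-8(17)-en-12-oate (5α-H, 9α-H, 10β-CH3) | COC(=O)C[C@H]1C(=C)CC[C@H]2C(C)(C)CCC[C@]12C | intermediate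
5 | methyl 13,14,15,16-tetranorlabd-7-en-12-oate (5α-H, 9α-H, 10β-CH3) | COC(=O)C[C@H]1C(C)=CC[C@H]2C(C)(C)CCC[C@]12C | intermediate
6 | 13,14,15,16-tetranorlabd-7-en-12-oic acid | OC(=O)C[C@H]1C(C)=CC[C@H]2C(C)(C)CCC[C@]12C | intermediate
7 | methyl (8β-H)-13,14,15,16-tetranorlabdan-12-oate (8α-CH3, 5α-H, 9α-H, 10β-CH3) | COC(=O)C[C@H]1[C@H](C)CC[C@H]2C(C)(C)CCC[C@]12C | intermediate
8 | (8β-H)-13,14,15,16-tetranorlabdan-12-oic acid (8α-CH3) | OC(=O)C[C@H]1[C@H](C)CC[C@H]2C(C)(C)CCC[C@]12C | intermediate
9 | N-acyloxyphthalimide (redox-active ester) of 6 | O=C(C[C@H]1C(C)=CC[C@H]2C(C)(C)CCC[C@]12C)ON1C(=O)c2ccccc2C1=O | intermediate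
10 | N-acyloxyphthalimide (redox-active ester) of 8 | O=C(C[C@H]1[C@H](C)CC[C@H]2C(C)(C)CCC[C@]12C)ON1C(=O)c2ccccc2C1=O | intermediate
11 | (8'β-H)-11-(drim-7-en-11-yl)drimane; halves joined C11–C11'; Δ7 half 5α-H, 9α-H, 10β-CH3; saturated half 5'α-H, 8'β-H, 9'α-H, 10'β-CH3 | CC1=CC[C@H]2C(C)(C)CCC[C@]2(C)[C@H]1CC[C@H]1[C@H](C)CC[C@H]2C(C)(C)CCC[C@]12C | intermediate
12 | 3β-hydroxy derivative of 11 on the Δ7 half | CC1=CC[C@H]2C(C)(C)[C@@H](O)CC[C@]2(C)[C@H]1CC[C@H]1[C@H](C)CC[C@H]2C(C)(C)CCC[C@]12C | intermediate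
13 | 3'β-hydroxy derivative of 11 on the saturated half | CC1=CC[C@H]2C(C)(C)CCC[C@]2(C)[C@H]1CC[C@H]1[C@H](C)CC[C@H]2C(C)(C)[C@@H](O)CC[C@]12C | intermediate
14 | CNP0194061.1, an onocer-7-ene-3,21-diol: 3β-OH, 5α-H, 9α-H, 10β-CH3, Δ7 half joined C11–C11' to a 3'β-OH, 5'α-H, 8'β-H (8'α-CH3), 9'α-H, 10'β-CH3 half | CC1=CC[C@H]2C(C)(C)[C@@H](O)CC[C@]2(C)[C@H]1CC[C@H]1[C@H](C)CC[C@H]2C(C)(C)[C@@H](O)CC[C@]12C | target

**Step count and risks**
Total step count: 6. Longest linear sequence: 5 steps (1 → 3 → 4 → 6 or 8 → 11 → 14; steps 3 and 4 are parallel branches from 4).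

Three steps most likely to fail:

Step 6 (the proposed hydroxylation). Risks are poor uptake of the C30 hydrocarbon, stalling at the mono-ols 12 and 13, and oxidation near the alkene. The fallback uses known chemistry, sets out from 1 and comes back at 14, by putting the oxygen in first where the enzymatic reaction is established. The known sclareolide-selective P450 BM3 variant hydroxylates 1 to 3β-hydroxysclareolide F1. TBSOTf/2,6-lutidine converts it into 3β-(tert-butyldimethylsilyloxy)sclareolide F2. F2 is then carried through the conditions of steps 1 to 5. KOH/MeOH gives potassium 3β-silyloxy-8α-hydroxy carboxylate F3 and MeI gives its methyl ester F4. SOCl2/pyridine gives the silyloxy exo-methylene ester F5. The cobalt-catalysed isomerisation gives the silyloxy Δ7 ester F6 and LiOH the silyloxy Δ7 acid F7. MHAT hydrogenation of F5 gives the silyloxy 8β-H ester F8 and LiOH the silyloxy 8β-H acid F9. The silyloxy Δ7 N-acyloxyphthalimide F10 and the silyloxy saturated N-acyloxyphthalimide F11 are formed and cross-coupled electrochemically to the bis-silyl ether of the target F12. Bu4NF (THF, 50 °C) then frees both alcohols to give 14.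

Step 5 (cross-coupling). Risks are the statistical product distribution, the hindered β-branched primary radicals, and a possible homoallyl (3-exo closure/ring-opening) rearrangement of the C11 radical of the Δ7 half. The fallback sets out from the esters 9 and 10, here isolated, and comes back at 11 by a cross-selective two-electron union. Photochemical decarboxylative iodination (LiI, PPh3, 456 nm, acetone) converts 9 into 11-iododrim-7-ene F13 and 10 into 11-iodo-(8β-H)-drimane F14. Mg in THF turns F14 into (8β-H)-drimane-11-ylmagnesium iodide F15. F15 is coupled with F13 under Li2CuCl4 catalysis (THF/NMP, 0 °C to rt; Kochi-type SN2 alkyl–alkyl coupling) to give 11 with no homodimer statistics.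

Step 4 (face selectivity at C8). Axial β delivery of hydrogen is needed but is syn to the axial C10 methyl, so the 8β-CH3 epimer may dominate. The fallback sets out from 4 and comes back at 7. Hydrogenation of 4 over Pd/C (zerovalent palladium on carbon; H2, EtOAc) delivers hydrogen mainly from the α face and gives methyl (8α-H)-13,14,15,16-tetranorlabdan-12-oate F16, the 8β-methyl epimer, mixed with 7. Photochemical HAT stereo-editing of the tertiary C8–H ((n-Bu4N)4[W10O32] 2 mol %, bis(4-chlorophenyl) disulfide 10 mol %, 390 nm, MeCN) then equilibrates the mixture to the thermodynamically favoured 7; C5 and C9 already hold their most stable configurations. The LiOH stage of step 4 converts 7 into 8.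

**Further compounds**
F1 | step 6 | 3β-hydroxysclareolide | O=C1C[C@H]2[C@](C)(O1)CC[C@H]3C(C)(C)[C@@H](O)CC[C@]23C
F2 | step 6 | 3β-(tert-butyldimethylsilyloxy)sclareolide | O=C1C[C@H]2[C@](C)(O1)CC[C@H]3C(C)(C)[C@@H](O[Si](C)(C)C(C)(C)C)CC[C@]23C
F3 | step 6 | potassium 3β-(tert-butyldimethylsilyloxy)-8α-hydroxy-13,14,15,16-tetranorlabdan-12-oate | [K+].[O-]C(=O)C[C@H]1[C@](C)(O)CC[C@H]2C(C)(C)[C@@H](O[Si](C)(C)C(C)(C)C)CC[C@]12C
F4 | step 6 | methyl 3β-(tert-butyldimethylsilyloxy)-8α-hydroxy-13,14,15,16-tetranorlabdan-12-oate | COC(=O)C[C@H]1[C@](C)(O)CC[C@H]2C(C)(C)[C@@H](O[Si](C)(C)C(C)(C)C)CC[C@]12C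
F5 | step 6 | methyl 3β-(tert-butyldimethylsilyloxy)-13,14,15,16-tetranorlabd-8(17)-en-12-oate | COC(=O)C[C@H]1C(=C)CC[C@H]2C(C)(C)[C@@H](O[Si](C)(C)C(C)(C)C)CC[C@]12C
F6 | step 6 | methyl 3β-(tert-butyldimethylsilyloxy)-13,14,15,16-tetranorlabd-7-en-12-oate | COC(=O)C[C@H]1C(C)=CC[C@H]2C(C)(C)[C@@H](O[Si](C)(C)C(C)(C)C)CC[C@]12C
F7 | step 6 | 3β-(tert-butyldimethylsilyloxy)-13,14,15,16-tetranorlabd-7-en-12-oic acid | OC(=O)C[C@H]1C(C)=CC[C@H]2C(C)(C)[C@@H](O[Si](C)(C)C(C)(C)C)CC[C@]12C
F8 | step 6 | methyl 3β-(tert-butyldimethylsilyloxy)-(8β-H)-13,14,15,16-tetranorlabdan-12-oate | COC(=O)C[C@H]1[C@H](C)CC[C@H]2C(C)(C)[C@@H](O[Si](C)(C)C(C)(C)C)CC[C@]12C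
F9 | step 6 | 3β-(tert-butyldimethylsilyloxy)-(8β-H)-13,14,15,16-tetranorlabdan-12-oic acid | OC(=O)C[C@H]1[C@H](C)CC[C@H]2C(C)(C)[C@@H](O[Si](C)(C)C(C)(C)C)CC[C@]12C
F10 | step 6 | N-acyloxyphthalimide of F7 | O=C(C[C@H]1C(C)=CC[C@H]2C(C)(C)[C@@H](O[Si](C)(C)C(C)(C)C)CC[C@]12C)ON1C(=O)c2ccccc2C1=O
F11 | step 6 | N-acyloxyphthalimide of F9 | O=C(C[C@H]1[C@H](C)CC[C@H]2C(C)(C)[C@@H](O[Si](C)(C)C(C)(C)C)CC[C@]12C)ON1C(=O)c2ccccc2C1=O
F12 | step 6 | 3,3'-bis(tert-butyldimethylsilyl) ether of 14 | CC1=CC[C@H]2C(C)(C)[C@@H](O[Si](C)(C)C(C)(C)C)CC[C@]2(C)[C@H]1CC[C@H]1[C@H](C)CC[C@H]2C(C)(C)[C@@H](O[Si](C)(C)C(C)(C)C)CC[C@]12C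
F13 | step 5 | 11-iododrim-7-ene | IC[C@H]1C(C)=CC[C@H]2C(C)(C)CCC[C@]12C
F14 | step 5 | 11-iodo-(8β-H)-drimane | IC[C@H]1[C@H](C)CC[C@H]2C(C)(C)CCC[C@]12C
F15 | step 5 | (8β-H)-drimane-11-ylmagnesium iodide | I[Mg]C[C@H]1[C@H](C)CC[C@H]2C(C)(C)CCC[C@]12C
F16 | step 4 | methyl (8α-H)-13,14,15,16-tetranorlabdan-12-oate (8β-CH3 epimer of 7) | COC(=O)C[C@H]1[C@@H](C)CC[C@H]2C(C)(C)CCC[C@]12C
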